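**Strategy.** The hydroquinone ring is built last, so no acid-sensitive prenylated hydroquinone is carried through the chain assembly. The arene (C1–C6; oxygens on C1 and C4, side-chain carbon C1' on C2) is cut into three pieces: C2–C3 from a terminal alkyne, C4–C5–C6 with the C4 oxygen from a methoxy(vinyl)carbene on chromium, and C1 with its oxygen from carbon monoxide. One Dötz benzannulation forms C3–C4, C1–C2 and C1–C6 and gives a para-oxygenated ring with the chain ortho to the free OH. The precursor is a C22 skipped enyne, made from β-cyclogeranyl phenyl sulfone and (E,E)-8-bromogeranyl acetate and extended by one ethynyl unit; the carbene complex is prepared fresh.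

Key step: step 12

Remark: the target has no stereocentre; its only stereochemical elements are the two E trisubstituted alkenes (C2'=C3' carried in from geranyl acetate, C6'=C7' set in step 4), and vinyllithium is taken to be generated from vinyl bromide and t-BuLi.

Step 1
Reactants: 1 β-cyclocitral
Product: 2 β-cyclogeraniol [(2,6,6-trimethylcyclohex-1-en-1-yl)methanol]
Conditions: NaBH4, MeOH, 0 °C
Reagents that add atoms: none
Why: 1,2-hydride reduction of a hindered enal by NaBH4; conjugate reduction does not compete at the fully substituted β-carbon.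

Step 2
Reactants: 2 β-cyclogeraniol
Product: 3 β-cyclogeranyl bromide [2-(bromomethyl)-1,3,3-trimethylcyclohexene]
Conditions: PBr3 (0.4 equiv), pyridine (cat.), Et2O, −10 → 0 °C; used crude at once
Reagents that add atoms: phosphorus tribromide, BrP(Br)Br
Why: PBr3 bromination of a primary allylic alcohol through its phosphite ester; the primary bromide next to the tetrasubstituted alkene is the stable allylic isomer.

Step 3
Reactants: 3 β-cyclogeranyl bromide
Product: 4 β-cyclogeranyl phenyl sulfone [1,3,3-trimethyl-2-[(phenylsulfonyl)methyl]cyclohexene]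
Conditions: PhSO2Na (1.5 equiv), DMF, rt
Reagents that add atoms: sodium benzenesulfinate, [Na+].[O-]S(=O)c1ccccc1
Why: SN2 S-alkylation of the sulfinate by the allylic bromide gives the sulfone, which is also the thermodynamically preferred allylic isomer.

Step 4
Reactants: 5 geranyl acetate
Product: 6 (2E,6E)-8-hydroxy-3,7-dimethylocta-2,6-dien-1-yl acetate
Conditions: SeO2 (0.1 equiv), t-BuOOH (70% aq.), salicylic acid (cat.), CH2Cl2, rt
Reagents that add atoms: tert-butyl hydroperoxide, CC(C)(C)OO (net oxygen source); selenium dioxide, O=[Se]=O (catalytic oxygen carrier)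
Why: SeO2-catalysed allylic oxidation (ene reaction, then [2,3]-sigmatropic shift) attacks the more electron-rich distal alkene at its E methyl group, which sets the 6E geometry of the new allylic alcohol.

Step 5
Reactants: 6 (2E,6E)-8-hydroxy-3,7-dimethylocta-2,6-dien-1-yl acetate
Product: 7 (2E,6E)-8-bromo-3,7-dimethylocta-2,6-dien-1-yl acetate
Conditions: CBr4, PPh3, CH2Cl2, 0 °C
Reagents that add atoms: carbon tetrabromide, BrC(Br)(Br)Br
Why: Appel bromination of a primary allylic alcohol by SN2 displacement of the alkoxyphosphonium ion under neutral conditions, so the acetate and both E alkenes are kept.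

Step 6
Reactants: 4 β-cyclogeranyl phenyl sulfone; 7 (2E,6E)-8-bromo-3,7-dimethylocta-2,6-dien-1-yl acetate
Product: 9 (2E,6E)-3,7-dimethyl-9-(phenylsulfonyl)-9-(2,6,6-trimethylcyclohex-1-en-1-yl)nona-2,6-dien-1-yl acetate (racemic at C9), via lithiated sulfone 8 (not isolated)
Conditions: n-BuLi (1.05 equiv), THF, −78 °C; then 7, THF, −78 → −20 °C
Reagents that add atoms: none
Why: Alkylation of an α-sulfonyl carbanion, in which the soft lithiated sulfone displaces the primary allylic bromide by SN2 at −78 °C faster than it attacks the acetate; the new stereocentre at the sulfone carbon forms racemic and is erased in step 7.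

Step 7
Reactants: 9 (2E,6E)-3,7-dimethyl-9-(phenylsulfonyl)-9-(2,6,6-trimethylcyclohex-1-en-1-yl)nona-2,6-dien-1-yl acetate
Product: 11 (2E,6E)-3,7-dimethyl-9-(2,6,6-trimethylcyclohex-1-en-1-yl)nona-2,6-dien-1-ol, via lithium alkoxide of the hydroxy sulfone 10 (not isolated)
Conditions: LiBHEt3 (6 equiv), THF, −78 → 0 °C; then PdCl2(dppp) (5 mol%; dppp = 1,3-bis(diphenylphosphino)propane), 0 °C → rt
Reagents that add atoms: none
Why: Palladium-catalysed reductive desulfonylation of an allylic sulfone: LiBHEt3 first reduces the acetate to an alkoxide that cannot ionise, then zerovalent palladium inserts into the allylic C–S bond and hydride is delivered to the less hindered exocyclic terminus of the π-allyl, so the tetrasubstituted ring alkene stays in place.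

Step 8
Reactants: 11 (2E,6E)-3,7-dimethyl-9-(2,6,6-trimethylcyclohex-1-en-1-yl)nona-2,6-dien-1-ol
Product: 12 2-[(3E,7E)-9-bromo-3,7-dimethylnona-3,7-dien-1-yl]-1,3,3-trimethylcyclohexene
Conditions: CBr4, PPh3, CH2Cl2, −20 → 0 °C
Reagents that add atoms: carbon tetrabromide, BrC(Br)(Br)Br
Why: Appel bromination gives the primary allylic bromide by SN2 without acid, which avoids allylic transposition and cation-type cyclisation of the polyene.

Step 9
Reactants: 12 2-[(3E,7E)-9-bromo-3,7-dimethylnona-3,7-dien-1-yl]-1,3,3-trimethylcyclohexene; 13 trimethylsilylacetylene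
Product: 15 trimethyl[(4E,8E)-5,9-dimethyl-11-(2,6,6-trimethylcyclohex-1-en-1-yl)undeca-4,8-dien-1-yn-1-yl]silane, via (trimethylsilylethynyl)magnesium bromide 14 (not isolated)
Conditions: 13, EtMgBr, THF, 0 °C → rt; then CuI (10 mol%), 12, THF, 0 °C → rt
Reagents that add atoms: none
Why: Copper-catalysed coupling of an alkynyl Grignard reagent with a primary allylic bromide; the disubstituted γ-carbon is hindered, so attack at the α-carbon should dominate and keep the E alkene, and the silyl cap prevents double alkylation.

Step 10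
Reactants: 15 trimethyl[(4E,8E)-5,9-dimethyl-11-(2,6,6-trimethylcyclohex-1-en-1-yl)undeca-4,8-dien-1-yn-1-yl]silane
Product: 16 2-[(3E,7E)-3,7-dimethylundeca-3,7-dien-10-yn-1-yl]-1,3,3-trimethylcyclohexene
Conditions: K2CO3, MeOH–THF, rt
Reagents that add atoms: none
Why: Methoxide-mediated protodesilylation of the alkynylsilane; K2CO3 at room temperature is too weak a base to isomerise the skipped enyne to an allene.

Step 11
Reactants: 17 chromium hexacarbonyl, Cr(CO)6; 18 vinyl bromide
Product: 21 pentacarbonyl[methoxy(vinyl)carbene]chromium, via vinyllithium 19 (not isolated), via lithium acylchromate 20 (not isolated)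
Conditions: 18, t-BuLi (2 equiv), Et2O, −78 °C; 17, −78 → 0 °C; then Me3OBF4, CH2Cl2, 0 °C; cold pentane/silica filtration under Ar, used the same day
Reagents that add atoms: trimethyloxonium tetrafluoroborate, C[O+](C)C.F[B-](F)(F)F
Why: Fischer carbene synthesis, in which vinyllithium from Br/Li exchange adds to a CO ligand of Cr(CO)6 and the resulting acylchromate is O-methylated by the hard electrophile Me3OBF4; the complex polymerises on standing, so it is kept cold and used at once.

Step 12
Reactants: 16 2-[(3E,7E)-3,7-dimethylundeca-3,7-dien-10-yn-1-yl]-1,3,3-trimethylcyclohexene; 21 pentacarbonyl[methoxy(vinyl)carbene]chromium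
Product: 23 4-methoxy-2-[(2E,6E)-3,7-dimethyl-9-(2,6,6-trimethylcyclohex-1-en-1-yl)nona-2,6-dien-1-yl]phenol, via tricarbonylchromium arene complex 22 (not isolated)
Conditions: 21 (1.5–2 equiv, fresh, added in portions), THF (degassed, dilute), 45–50 °C, Ar; then air, Et2O, rt; Et3N-deactivated silica
Reagents that add atoms: none
Why: Thermal loss of one CO ligand from 21 frees a site for the terminal alkyne of 16, which inserts into the Cr=C bond to give a vinylcarbene; CO insertion then gives a chromium-bound dienylketene. The six-membered ring closes by 6π electrocyclisation of this dienylketene (ketene carbon C1 to vinyl terminus C6), and enolisation of the cyclohexadienone gives the phenol as its Cr(CO)3 complex 22, which air decomplexes. This is the Dötz benzannulation of an alkenyl(alkoxy)carbene chromium complex with a terminal alkyne, a known reaction class. No stereocentre is formed, and both E alkenes should survive because the medium is neutral, isolated tri- and tetrasubstituted alkenes do not cyclopropanate with such carbenes at this temperature, and the skipped position of the nearest alkene rules out intramolecular capture of the vinylcarbene. The required regiochemistry (chain ortho to OH, meta to OMe) comes from the insertion step, where the unsubstituted alkyne carbon bonds to the carbene carbon and the carbon bearing the CH2 chain ends up beside the CO-derived carbon. Phenol formation over furan or five-membered-ring products is favoured by the alkenyl carbene and by THF, and the lability of 21 is met by using it fresh and in excess over the valuable alkyne.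

Step 13
Reactants: 23 4-methoxy-2-[(2E,6E)-3,7-dimethyl-9-(2,6,6-trimethylcyclohex-1-en-1-yl)nona-2,6-dien-1-yl]phenol
Product: 25 jaspaquinol [2-[(2E,6E)-3,7-dimethyl-9-(2,6,6-trimethylcyclohex-1-en-1-yl)nona-2,6-dien-1-yl]benzene-1,4-diol], via jaspaquinone 24 (not isolated)
Conditions: (NH4)2Ce(NO3)6 (2.2 equiv), MeCN–H2O, 0 °C, short contact; Et2O extraction; then aq. Na2S2O4, rt, Ar, degassed solvents
Reagents that add atoms: water, O
Why: Oxidative demethylation, in which tetravalent cerium oxidises the electron-rich para-methoxyphenol, water adds at the methoxy-bearing carbon and methanol is lost to give the quinone, followed by dithionite reduction to the hydroquinone under near-neutral conditions that should not close a chroman.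

**Compound list**

1 | β-cyclocitral | CC1=C(C=O)C(C)(C)CCC1 | starting material
2 | β-cyclogeraniol, (2,6,6-trimethylcyclohex-1-en-1-yl)methanol | CC1=C(CO)C(C)(C)CCC1 | intermediate
3 | β-cyclogeranyl bromide, 2-(bromomethyl)-1,3,3-trimethylcyclohexene | CC1=C(CBr)C(C)(C)CCC1 | intermediate
4 | β-cyclogeranyl phenyl sulfone, 1,3,3-trimethyl-2-[(phenylsulfonyl)methyl]cyclohexene | CC1=C(CS(=O)(=O)c2ccccc2)C(C)(C)CCC1 | intermediate
5 | geranyl acetate | CC(C)=CCC/C(C)=C/COC(C)=O | starting material
6 | (2E,6E)-8-hydroxy-3,7-dimethylocta-2,6-dien-1-yl acetate | OC/C(C)=C/CC/C(C)=C/COC(C)=O | intermediate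
7 | (2E,6E)-8-bromo-3,7-dimethylocta-2,6-dien-1-yl acetate | BrC/C(C)=C/CC/C(C)=C/COC(C)=O | intermediate
8 | lithiated sulfone, [(phenylsulfonyl)(2,6,6-trimethylcyclohex-1-en-1-yl)methyl]lithium | [Li]C(S(=O)(=O)c1ccccc1)C1=C(C)CCCC1(C)C | intermediate
9 | (2E,6E)-3,7-dimethyl-9-(phenylsulfonyl)-9-(2,6,6-trimethylcyclohex-1-en-1-yl)nona-2,6-dien-1-yl acetate (racemic at C9) | CC(=O)OC/C=C(\C)CC/C=C(\C)CC(S(=O)(=O)c1ccccc1)C1=C(C)CCCC1(C)C | intermediate
10 | lithium (2E,6E)-3,7-dimethyl-9-(phenylsulfonyl)-9-(2,6,6-trimethylcyclohex-1-en-1-yl)nona-2,6-dien-1-olate (racemic) | [Li]OC/C=C(\C)CC/C=C(\C)CC(S(=O)(=O)c1ccccc1)C1=C(C)CCCC1(C)C | intermediate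
11 | (2E,6E)-3,7-dimethyl-9-(2,6,6-trimethylcyclohex-1-en-1-yl)nona-2,6-dien-1-ol | OC/C=C(\C)CC/C=C(\C)CCC1=C(C)CCCC1(C)C | intermediate
12 | 2-[(3E,7E)-9-bromo-3,7-dimethylnona-3,7-dien-1-yl]-1,3,3-trimethylcyclohexene | BrC/C=C(\C)CC/C=C(\C)CCC1=C(C)CCCC1(C)C | intermediate
13 | trimethylsilylacetylene | C#C[Si](C)(C)C | starting material
14 | (trimethylsilylethynyl)magnesium bromide | C[Si](C)(C)C#C[Mg]Br | intermediate
15 | trimethyl[(4E,8E)-5,9-dimethyl-11-(2,6,6-trimethylcyclohex-1-en-1-yl)undeca-4,8-dien-1-yn-1-yl]silane | C[Si](C)(C)C#CC/C=C(\C)CC/C=C(\C)CCC1=C(C)CCCC1(C)C | intermediate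
16 | 2-[(3E,7E)-3,7-dimethylundeca-3,7-dien-10-yn-1-yl]-1,3,3-trimethylcyclohexene | C#CC/C=C(\C)CC/C=C(\C)CCC1=C(C)CCCC1(C)C | intermediate
17 | chromium hexacarbonyl, Cr(CO)6 | O=C=[Cr](=C=O)(=C=O)(=C=O)(=C=O)=C=O | starting material
18 | vinyl bromide | C=CBr | starting material
19 | vinyllithium | [Li]C=C | intermediate
20 | lithium pentacarbonyl(1-oxidoprop-2-en-1-ylidene)chromate (lithium acylchromate) | [Li+].[O-]C(C=C)=[Cr](=C=O)(=C=O)(=C=O)(=C=O)=C=O | intermediate
21 | pentacarbonyl[methoxy(vinyl)carbene]chromium (zerovalent chromium) | COC(C=C)=[Cr](=C=O)(=C=O)(=C=O)(=C=O)=C=O | intermediate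
22 | tricarbonyl(η6-arene)chromium complex of 23 (arene face-bound to Cr; written as two components) | COc1ccc(O)c(C/C=C(\C)CC/C=C(\C)CCC2=C(C)CCCC2(C)C)c1.O=C=[Cr](=C=O)=C=O | intermediate
23 | 4-methoxy-2-[(2E,6E)-3,7-dimethyl-9-(2,6,6-trimethylcyclohex-1-en-1-yl)nona-2,6-dien-1-yl]phenol | COc1ccc(O)c(C/C=C(\C)CC/C=C(\C)CCC2=C(C)CCCC2(C)C)c1 | intermediate
24 | jaspaquinone, 2-[(2E,6E)-3,7-dimethyl-9-(2,6,6-trimethylcyclohex-1-en-1-yl)nona-2,6-dien-1-yl]cyclohexa-2,5-diene-1,4-dione | O=C1C=CC(=O)C(C/C=C(\C)CC/C=C(\C)CCC2=C(C)CCCC2(C)C)=C1 | intermediate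
25 | jaspaquinol, 2-[(2E,6E)-3,7-dimethyl-9-(2,6,6-trimethylcyclohex-1-en-1-yl)nona-2,6-dien-1-yl]benzene-1,4-diol | CC1=C(CC/C(C)=C/CC/C(C)=C/Cc2cc(O)ccc2O)C(C)(C)CCC1 | target

**Count.** Total steps: 13. Longest linear sequence: 10 steps (1, 2, 3, 6, 7, 8, 9, 10, 12, 13).

**Steps most likely to fail**

Step 12. The vinyl carbene complex may polymerise or decay faster than the alkyne inserts, or the terminal alkyne may oligomerise at chromium, so that little arene forms. The fallback gives up the ring construction and sets out from bromide 12. 1,4-Dimethoxybenzene is lithiated (n-BuLi, TMEDA, Et2O, 0 °C) to 2,5-dimethoxyphenyllithium F1, which with CuBr·SMe2 as catalyst alkylates 12 at its primary carbon to give 2-[(2E,6E)-3,7-dimethyl-9-(2,6,6-trimethylcyclohex-1-en-1-yl)nona-2,6-dien-1-yl]-1,4-dimethoxybenzene F2. Oxidation of F2 with (NH4)2Ce(NO3)6 in MeCN–H2O at 0 °C returns to the route at quinone 24, which the dithionite half of step 13 reduces to 25.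

Step 11. The parent vinyl complex may be lost through Michael-type polymerisation during methylation and isolation. The fallback sets out from Cr(CO)6 17 and uses a silyl-stabilised equivalent. (E)-(2-Bromovinyl)trimethylsilane and t-BuLi (Et2O, −78 °C) give (E)-(2-lithiovinyl)trimethylsilane F3, which adds to 17 to give the lithium acylchromate F4. Me3OBF4 converts F4 into pentacarbonyl{methoxy[(E)-2-(trimethylsilyl)vinyl]carbene}chromium F5, a β-silyl vinylcarbene complex of a type known to be storable. Heating F5 with alkyne 16 in THF at 50 °C should, after a shift of silicon from carbon to oxygen in the cyclohexadienone intermediate and air decomplexation, give the aryl trimethylsilyl ether F6. K2CO3 in MeOH removes the silyl group and the route is rejoined at methoxyphenol 23.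

Step 7. If acetate cleavage is incomplete when the catalyst is added, the allylic C–O bond may undergo hydrogenolysis through a π-allyl palladium species; oxidative addition at the hindered allylic sulfone may also be slow and let the ring alkene migrate. The fallback sets out from 9 and separates the two events. K2CO3 in MeOH gives the hydroxy sulfone F7, and lithium in ethylamine–THF at −78 °C (dissolving-metal desulfonylation, with the alkoxide shielding the allylic C–O bond) then cleaves the C–S bond and returns to the route at alcohol 11.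

**Further compounds**

F1 | step 12 | 2,5-dimethoxyphenyllithium | [Li]c1cc(OC)ccc1OC
F2 | step 12 | 2-[(2E,6E)-3,7-dimethyl-9-(2,6,6-trimethylcyclohex-1-en-1-yl)nona-2,6-dien-1-yl]-1,4-dimethoxybenzene | COc1ccc(OC)c(C/C=C(\C)CC/C=C(\C)CCC2=C(C)CCCC2(C)C)c1
F3 | step 11 | (E)-(2-lithiovinyl)trimethylsilane | [Li]/C=C/[Si](C)(C)C
F4 | step 11 | lithium pentacarbonyl[(E)-1-oxido-3-(trimethylsilyl)prop-2-en-1-ylidene]chromate | [Li+].[O-]C(/C=C/[Si](C)(C)C)=[Cr](=C=O)(=C=O)(=C=O)(=C=O)=C=O
F5 | step 11 | pentacarbonyl{methoxy[(E)-2-(trimethylsilyl)vinyl]carbene}chromium | COC(/C=C/[Si](C)(C)C)=[Cr](=C=O)(=C=O)(=C=O)(=C=O)=C=O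
F6 | step 11 | {4-methoxy-2-[(2E,6E)-3,7-dimethyl-9-(2,6,6-trimethylcyclohex-1-en-1-yl)nona-2,6-dien-1-yl]phenoxy}trimethylsilane | COc1ccc(O[Si](C)(C)C)c(C/C=C(\C)CC/C=C(\C)CCC2=C(C)CCCC2(C)C)c1
F7 | step 7 | (2E,6E)-3,7-dimethyl-9-(phenylsulfonyl)-9-(2,6,6-trimethylcyclohex-1-en-1-yl)nona-2,6-dien-1-ol (racemic) | OC/C=C(\C)CC/C=C(\C)CC(S(=O)(=O)c1ccccc1)C1=C(C)CCCC1(C)C
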